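**Retrosynthetic overview**

- Feature: petrosin A is a meso dimer of two quinolizidin-2-ones. In each half, ring A (N5–C4–C3–C2–C1–C9a) is a fully reduced 3,5-dialkyl-4-pyridone (Me on C3, chain on C1). Its C9a is bonded to C9, which hangs three methylenes (C6–C8) from N5. C9–(CH2)5–C1' and C9'–(CH2)5–C1 complete the 16-membered carbocycle.
- Key disconnection: both C9–C9a bonds are cut homolytically to C9 radicals (from C9 carboxylic acids) and aromatic pyridones. This leads back to a 24-membered N,C-linked bis(4-pyridone) cyclophane. A methoxycarbonyl group is added on C4 to close off the second carbon next to nitrogen.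
- The cyclophane is cut at both nitrogens into two molecules of one amino acid 4-pyrone (head-to-tail pyrone-to-pyridone exchange). The pyrone comes from an aldehyde enamine, propionyl chloride and dimethyl oxalate. The chain comes from two alkylations of di-tert-butyl malonate.
- Ring order: pyrone (step 5); two rings A plus the 24-membered ring (step 7); two piperidine rings B with contraction to the 16-membered ring (step 8). Rings A are then saturated, the C4 esters excised and C1/C3 equilibrated (steps 9 to 11).

Key step: step 8

Remark: petrosin numbering is used for each half and for its precursors (N5; C1 to C4 in ring A; C6 to C9 in ring B; C9a at the fusion). Primes mark the second half.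
Remark: petrosin A is meso, so no absolute control is needed. Chiral intermediates are racemic, and SMILES from 18 on give the relative configuration of the meso series. Centres left unmarked are mixtures that are erased or equilibrated later.

**Route**

Step 1
Reactants: 1 di-tert-butyl malonate; 2 tert-butyl (3-bromopropyl)carbamate
Product: 3 di-tert-butyl 2-{3-[(tert-butoxycarbonyl)amino]propyl}malonate
Conditions: NaH, THF/DMF, 0 to 50 °C (1 in excess)
Reagents that add atoms: none
Why: Malonic ester alkylation (SN2): the sodium enolate of 1, kept in excess against dialkylation, displaces the primary bromide, while the carbamate N–H is much less acidic than the malonate C–H and stays untouched.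

Step 2
Reactants: 3 monoalkyl malonate; 4 8-bromooct-1-ene
Product: 5 di-tert-butyl 2-{3-[(tert-butoxycarbonyl)amino]propyl}-2-(oct-7-en-1-yl)malonate
Conditions: NaH (1.05 equiv), Bu4NI (cat.), DMF, 0 to 60 °C
Reagents that add atoms: none
Why: Second malonic ester alkylation (SN2) builds the quaternary carbon that becomes C9; one equivalent of base takes only the remaining malonate C–H, and the product has no acidic C–H left, so it cannot react further.

Step 3
Reactants: 5 octenyl malonate
Product: 7 di-tert-butyl 2-{3-[(tert-butoxycarbonyl)amino]propyl}-2-(7-oxoheptyl)malonate, via secondary ozonide 6 (not isolated)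
Conditions: O3, CH2Cl2, −78 °C; then Me2S, −78 °C to rt
Reagents that add atoms: ozone, [O-][O+]=O
Why: Ozonolysis (Criegee mechanism) with reductive work-up cleaves the only alkene to the aldehyde whose CH2–CHO end becomes C1 and C9a; carbamate and tert-butyl esters are inert to ozone.

Step 4
Reactants: 7 aldehyde; 8 propionyl chloride
Product: 10 (E)-enaminone di-tert-butyl 2-{3-[(tert-butoxycarbonyl)amino]propyl}-2-[6-(morpholin-4-ylmethylidene)-7-oxononyl]malonate, via morpholine enamine 9 (not isolated)
Conditions: morpholine, 4 Å MS, toluene, 0 °C to rt; then 8, Et3N, CH2Cl2, 0 °C to rt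
Reagents that add atoms: morpholine, C1COCCN1
Why: Stork enamine acylation: the nucleophilic β-carbon of the aldehyde enamine takes the propionyl group and Et3N removes HCl to give the push–pull enaminone, which fixes already in the open chain that the long chain sits on future C1 and that the ethyl group supplies C3 and its methyl.

Step 5
Reactants: 10 enaminone; 11 dimethyl oxalate
Product: 13 methyl 5-substituted 3-methyl-4-oxo-4H-pyran-2-carboxylate (side chain: (CH2)5–C(CO2tBu)2–(CH2)3NHBoc), via 2,4-dioxo ester 12 (not isolated)
Conditions: LiN(SiMe3)2 (2.2 equiv), THF, −78 °C; 11, −78 to 0 °C; then AcOH, 50 °C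
Reagents that add atoms: none
Why: Crossed Claisen condensation of the kinetic α'-enolate of the vinylogous amide (the second equivalent of base covers the N–H) with non-enolisable dimethyl oxalate, then acid-promoted addition–elimination in which the new enol oxygen displaces morpholine, the established route from enaminones to 4-pyrone-2-carboxylates; only the ethyl CH2 can react, so the ester ends up next to the methyl-bearing carbon.

Step 6
Reactants: 13 protected pyrone
Product: 15 racemic amino acid pyrone as its trifluoroacetate (H3N+–(CH2)3–CH(CO2H)–(CH2)5–pyrone), via aminomalonic acid trifluoroacetate 14 (not isolated)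
Conditions: CF3CO2H/CH2Cl2 1:1, rt; evaporate; AcOH, 115 °C
Reagents that add atoms: trifluoroacetic acid, OC(=O)C(F)(F)F
Why: Acidolysis of the Boc group and both tert-butyl esters (loss of isobutene) and thermal decarboxylation of the dialkylmalonic acid through its cyclic six-membered transition state; the amine stays protonated and cannot attack the pyrone, the methyl ester survives, and the new C9 centre is racemic, which is harmless because step 8 erases it.

Step 7
Reactants: 15 amino acid pyrone trifluoroacetate (two molecules)
Product: 17 24-membered N,C-linked bis(2-methoxycarbonyl-3-methyl-4-pyridone) cyclophane diacid (CO2Me on C4/C4' and CO2H on C9/C9'), via linear dimer 16 (not isolated)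
Conditions: slow addition of 15 to Et3N, MeOH, 65 °C (final about 2 mM); acidic work-up
Reagents that add atoms: none
Why: Two pyrone-to-pyridone exchanges (aza-Michael addition at the unsubstituted ring CH, ring opening, recondensation on the keto ester carbon with loss of water) join two molecules head to tail; running it on the carboxylate avoids the δ-lactam that a free amine would form with a C9 ester, slow addition favours ring closure of 16 over chain growth, and the one-molecule alternative would be a strained [9]metacyclophane-type pyridone.

Step 8
Reactants: 17 bis-pyridone cyclophane diacid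
Product: 19 meso bis(dihydropyridone) diester macrocycle (petrosin A carrying a C3=C4 alkene plus a C4 CO2Me group in each half), via half-closed 20-membered acid 18 (not isolated)
Conditions: Ir[dF(CF3)ppy]2(dtbbpy)PF6 (2 mol %), Cs2CO3 (1.1 equiv), degassed DMSO (2 mM), 450 nm LEDs, 25 °C
Reagents that add atoms: none
Why: Proposed new method: the excited trivalent-iridium complex oxidises each caesium carboxylate, loss of CO2 leaves a nucleophilic secondary radical at C9, this adds to the C9a–H carbon of the pyridone held through N5 and C6–C8, and the C1 α-keto radical so formed is reduced by the divalent-iridium state to an enolate that is protonated at C1, so the step is redox-neutral; the closest known reactions are the photoredox decarboxylative Giese reaction and 6-exo alkyl radical cyclisation onto 2,3-dihydro-4-pyridones, and what is unprecedented is an aromatic N-alkyl-4-pyridone as acceptor, used twice across a macrocycle. Each ring B (N5, C6, C7, C8, C9, C9a) closes 6-exo-trig, and the large ring shrinks from 24 through 20 (in 18) to 16 members. C9 and C9a are set together by a chair-like transition state in which the pentamethylene chain on C9 is equatorial rather than over the pyridone face, which puts H9 and H9a trans. C1 is set by axial protonation of the enolate anti to the pseudoaxial C9a–C9 bond (H1 cis to H9a) and can still be corrected in step 11. The step needs attack at C9a and not at C4, the other carbon next to N5 and equally 6-exo: the methoxycarbonyl group on C4 secures this, because a substituent on the attacked carbon strongly retards alkyl radical addition, and it also lowers the acceptor LUMO. Nothing links the two closures, so the meso series (drawn) and the C2-symmetric series are both expected and are carried together to step 11.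

Step 9
Reactants: 19 bis(dihydropyridone) diester
Product: 21 macrocyclic bis(2-oxoquinolizidine-4-carboxylic acid) as a C1/C3/C4 epimer mixture, via saturated diester 20 (not isolated)
Conditions: Zn dust, AcOH, rt; filter, evaporate; 3 M aq HCl, 80 °C; ion exchange
Reagents that add atoms: water, O
Why: Dissolving-metal conjugate reduction of an ene-1,4-dicarbonyl unit (MeO2C–C4=C3–C2=O, the method also used for 2,3-dihydro-4-pyridones), followed by acid-catalysed ester hydrolysis in which the protonated amine cannot undergo retro-Michael opening; C3 and C4 form unselectively, but C4 loses its stereocentre in step 10 and C3 is equilibrated in step 11.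

Step 10
Reactants: 21 bis(α-amino acid)
Product: 22 petrosin A skeleton as a C1/C3 epimer mixture
Conditions: Ir[dF(CF3)ppy]2(dtbbpy)PF6 (1 mol %), 2,4,6-triisopropylbenzenethiol (20 mol %), K2HPO4, MeCN/H2O, 450 nm LEDs, rt, stopped at full conversion
Reagents that add atoms: none
Why: Photoredox hydrodecarboxylation: the α-amino carboxylate is the most easily oxidised group, loss of CO2 gives the α-amino radical at C4, which takes a hydrogen atom from the thiol (the thiolate is regenerated by the reduced catalyst), so C4 becomes the CH2 of the target and no stereocentre is created.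

Step 11
Reactants: 22 epimer mixture
Product: 23 petrosin A
Conditions: K2CO3, MeOH, rt; chromatography on basic alumina
Reagents that add atoms: none
Why: Base-mediated epimerisation through the C2 enolates drives each half to its most stable arrangement, a trans-fused quinolizidinone with the C3 methyl equatorial and the C1 chain axial (H1 cis to H9a), because an equatorial C1 chain would clash in a syn-pentane fashion with the equatorial C9 chain; C9 and C9a are not touched, and the meso compound is separated from its C2-symmetric diastereomer by chromatography.

**Compound list**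

1 | di-tert-butyl malonate | CC(C)(C)OC(=O)CC(=O)OC(C)(C)C | starting material
2 | tert-butyl (3-bromopropyl)carbamate | CC(C)(C)OC(=O)NCCCBr | starting material
3 | di-tert-butyl 2-{3-[(tert-butoxycarbonyl)amino]propyl}malonate | CC(C)(C)OC(=O)NCCCC(C(=O)OC(C)(C)C)C(=O)OC(C)(C)C | intermediate
4 | 8-bromooct-1-ene | C=CCCCCCCBr | starting material
5 | di-tert-butyl 2-{3-[(tert-butoxycarbonyl)amino]propyl}-2-(oct-7-en-1-yl)malonate | CC(C)(C)OC(=O)NCCCC(CCCCCCC=C)(C(=O)OC(C)(C)C)C(=O)OC(C)(C)C | intermediate
6 | secondary ozonide (3-substituted 1,2,4-trioxolane) of 5 | CC(C)(C)OC(=O)NCCCC(CCCCCCC1OCOO1)(C(=O)OC(C)(C)C)C(=O)OC(C)(C)C | intermediate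
7 | di-tert-butyl 2-{3-[(tert-butoxycarbonyl)amino]propyl}-2-(7-oxoheptyl)malonate | CC(C)(C)OC(=O)NCCCC(CCCCCCC=O)(C(=O)OC(C)(C)C)C(=O)OC(C)(C)C | intermediate
8 | propionyl chloride | CCC(=O)Cl | starting material
9 | (E)-morpholine enamine of 7 | CC(C)(C)OC(=O)NCCCC(CCCCC/C=C/N1CCOCC1)(C(=O)OC(C)(C)C)C(=O)OC(C)(C)C | intermediate
10 | (E)-enaminone, 6-(morpholin-4-ylmethylidene)-7-oxononyl malonate | CCC(=O)/C(CCCCCC(CCCNC(=O)OC(C)(C)C)(C(=O)OC(C)(C)C)C(=O)OC(C)(C)C)=C/N1CCOCC1 | intermediate
11 | dimethyl oxalate | COC(=O)C(=O)OC | starting material
12 | methyl 3-methyl-2,4-dioxo ester still carrying the enaminone | COC(=O)C(=O)C(C)C(=O)/C(CCCCCC(CCCNC(=O)OC(C)(C)C)(C(=O)OC(C)(C)C)C(=O)OC(C)(C)C)=C/N1CCOCC1 | intermediate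
13 | protected pyrone, methyl 3-methyl-4-oxo-4H-pyran-2-carboxylate with the malonate chain on C5 | COC(=O)C1=C(C)C(=O)C(CCCCCC(CCCNC(=O)OC(C)(C)C)(C(=O)OC(C)(C)C)C(=O)OC(C)(C)C)=CO1 | intermediate
14 | aminomalonic acid pyrone, trifluoroacetate | COC(=O)C1=C(C)C(=O)C(CCCCCC(CCCN)(C(=O)O)C(=O)O)=CO1.OC(=O)C(F)(F)F | intermediate
15 | racemic amino acid pyrone, trifluoroacetate | COC(=O)C1=C(C)C(=O)C(CCCCCC(CCCN)C(=O)O)=CO1.OC(=O)C(F)(F)F | intermediate
16 | linear head-to-tail dimer (amine end, one pyridone, pyrone end, two CO2H) | NCCCC(C(=O)O)CCCCCC1=CN(CCCC(C(=O)O)CCCCCC2=COC(C(=O)OC)=C(C)C2=O)C(C(=O)OC)=C(C)C1=O | intermediate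
17 | 24-membered bis(2-methoxycarbonyl-3-methyl-4-pyridone) cyclophane 9,9'-diacid (meso and racemic forms at C9/C9', erased in step 8) | CC1=C(C(=O)OC)N2CCCC(C(=O)O)CCCCCC3=CN(CCCC(C(=O)O)CCCCCC(C1=O)=C2)C(C(=O)OC)=C(C)C3=O | intermediate
18 | half-closed 20-membered acid (one dihydropyridone half, one pyridone half; H9/H9a trans, H1/H9a cis) | CC1=C(C(=O)OC)N2CCC[C@@H]3CCCCCC4=CN(CCCC(C(=O)O)CCCCC[C@@H](C1=O)[C@H]32)C(C(=O)OC)=C(C)C4=O | intermediate
19 | meso bis(dihydropyridone) diester macrocycle (H9/H9a trans, H1/H9a cis in both halves) | CC1=C(C(=O)OC)N2CCC[C@@H]3CCCCC[C@@H]4C(=O)C(C)=C(C(=O)OC)N5CCC[C@@H](CCCCC[C@@H](C1=O)[C@H]32)[C@H]45 | intermediate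
20 | saturated diester, bis(methyl 2-oxoquinolizidine-4-carboxylate) macrocycle (C1, C3, C4 mixtures) | CC1C(C(=O)OC)N2CCC[C@@H]3CCCCCC4C(=O)C(C)C(C(=O)OC)N5CCC[C@@H](CCCCCC(C1=O)[C@H]32)[C@H]45 | intermediate
21 | bis(2-oxoquinolizidine-4-carboxylic acid) macrocycle (C1, C3, C4 mixtures) | CC1C(C(=O)O)N2CCC[C@@H]3CCCCCC4C(=O)C(C)C(C(=O)O)N5CCC[C@@H](CCCCCC(C1=O)[C@H]32)[C@H]45 | intermediate
22 | petrosin A skeleton, C1/C3 epimer mixture | CC1CN2CCC[C@@H]3CCCCCC4C(=O)C(C)CN5CCC[C@@H](CCCCCC(C1=O)[C@H]32)[C@H]45 | intermediate
23 | petrosin A | C[C@@H]1CN2CCC[C@@H]3CCCCC[C@@H]4C(=O)[C@@H](C)CN5CCC[C@@H](CCCCC[C@@H](C1=O)[C@H]32)[C@H]45 | target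

**Step count**

Total step count: 11. Longest linear sequence: 11 steps (from 1 and 2).

**Steps most likely to fail**

Step 8.
- What may go wrong: addition to the aromatic ring may be slower than hydrogen abstraction by the C9 radical, which would give protodecarboxylation without ring closure. Facial selectivity at C9/C9a may also be poor.
- Fallback (polar closure, from 17 back to 19): 17 is treated with excess Me3SiOTf and Et3N in CH2Cl2. The acids become bis(trimethylsilyl) ketene acetals, and the pyridone oxygens are silylated to 4-silyloxypyridinium triflates.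
- C9 then adds to C9a in a 6-exo Mukaiyama–Mannich-type closure. This is the known addition of silyl ketene acetals to activated pyridinium salts, and the ester again keeps it away from C4.
- Aqueous work-up gives the bis(dihydropyridone) 9,9'-dicarboxylic acid F1 with C9 quaternary.
- Photoredox hydrodecarboxylation of these tertiary acids (same iridium catalyst, arenethiol, base) then delivers hydrogen to the less hindered face of each ring C9 radical. N5 is still a non-oxidisable vinylogous amide at this stage. The route is rejoined at 19.

Step 7.
- What may go wrong: chain growth to oligomers, closure of a single molecule to a 12-membered ring after the first aza-Michael addition, and aminolysis of the methyl ester can all compete with cyclodimerisation.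
- Fallback (stepwise, from 13 and 15 back to 17): 15 is added slowly to a several-fold excess of 13 with Et3N in MeOH at 65 °C. Its amine then meets almost only the pyrone of 13, which gives the protected linear dimer F2. The excess 13 is recovered.
- The treatment of step 6 (CF3CO2H, then AcOH at 115 °C) passes through the linear aminomalonic acid trifluoroacetate F3 and gives 16 as its trifluoroacetate.
- 16 is closed in a purely unimolecular pyrone-to-pyridone exchange at high dilution (Et3N, MeOH, 65 °C) to 17.

Step 10.
- What may go wrong: the photocatalyst may also oxidise the product tertiary amine. Reversible hydrogen atom transfer at C9a would then erode the trans H9/H9a relationship.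
- Fallback (no radical next to nitrogen, from 21 back to 22): heating 21 with POCl3 causes decarbonylation of the α-tertiary amino acid to the C4 iminium ion.
- On work-up with aqueous K2CO3 the iminium ion loses the C3 proton and gives the ester-free bis-enaminone F4 (petrosin A with a C3=C4 alkene in each half).
- Conjugate reduction with LiBH(s-Bu)3 in THF at −78 °C and protonation of the enolates give 22.

**Further compounds**

F1 | step 8 | bis(dihydropyridone) diester macrocycle with a CO2H group on quaternary C9 and C9' (configuration not assigned) | CC1=C(C(=O)OC)N2CCCC3(C(=O)O)CCCCCC4C(=O)C(C)=C(C(=O)OC)N5CCCC(C(=O)O)(CCCCCC(C1=O)C32)C45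
F2 | step 7 | protected linear dimer (NHBoc and di-tert-butyl malonate end, one pyridone, pyrone end) | CC(C)(C)OC(=O)NCCCC(C(=O)OC(C)(C)C)(C(=O)OC(C)(C)C)CCCCCC1=CN(CCCC(C(=O)O)CCCCCC2=COC(C(=O)OC)=C(C)C2=O)C(C(=O)OC)=C(C)C1=O
F3 | step 7 | linear aminomalonic acid trifluoroacetate | NCCCC(C(=O)O)(C(=O)O)CCCCCC1=CN(CCCC(C(=O)O)CCCCCC2=COC(C(=O)OC)=C(C)C2=O)C(C(=O)OC)=C(C)C1=O.OC(=O)C(F)(F)F
F4 | step 10 | ester-free meso bis-enaminone (C1 epimer mixture) | CC1=CN2CCC[C@@H]3CCCCCC4C(=O)C(C)=CN5CCC[C@@H](CCCCCC(C1=O)[C@H]32)[C@H]45
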